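**Retrosynthetic overview**

1. Target acid ⇐ its methyl ester; the (3R)-carbinol ⇐ oxazaborolidine-catalysed reduction of an α-methylene ketone ⇐ a dioxane aldehyde plus an alkenyllithium made from dihydro-β-ionone (Shapiro reaction; the cyclohexene ring is bought, not built).
2. Dioxane aldehyde ⇐ ozonolysis of the spare enoate arm of a dioxane bis-ester.
3. 1,2-Dioxane ring (the only ring formed; C2, C3 and C6 set together) ⇐ organocatalytic desymmetrising peroxy-Michael cyclisation of an achiral tertiary hydroperoxide carrying two identical (E)-2-methylenoate arms.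
4. Hydroperoxide ⇐ Co-catalysed hydroperoxysilylation of a symmetrical triene ⇐ two-directional half-reduction/Wittig of diethyl 4-methylideneheptanedioate ⇐ diethyl 4-oxoheptanedioate.

The pseudo-enantiomer of the squaramide in step 4 (quinine- or quinidine-derived) is chosen by experiment so that the (2R,3S,6R) product is formed.

**Route**

Step 1
Reactants: 1 diethyl 4-oxoheptanedioate
Product: 2 diethyl 4-methylideneheptanedioate
Conditions: Ph3PCH3Br (1.3 equiv), KOtBu (1.25 equiv), THF, 0 °C → rt
Reagents that add atoms: methyltriphenylphosphonium bromide C[P+](c1ccccc1)(c1ccccc1)c1ccccc1.[Br-]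
Why: Wittig methylenation, in which the non-stabilised ylide reacts with the ketone far faster than with the two ethyl esters, installs the 1,1-disubstituted alkene that later becomes C6 and its methyl group; no stereocentre is formed.

Step 2
Reactants: 2 diethyl 4-methylideneheptanedioate, 3 methyl 2-(triphenyl-λ5-phosphanylidene)propanoate
Product: 5 dimethyl (2E,9E)-2,10-dimethyl-6-methylideneundeca-2,9-dienedioate, via 4-methylideneheptanedial 4 (not isolated)
Conditions: i-Bu2AlH (2.2 equiv), CH2Cl2, –78 °C; then 3 (2.5 equiv), –78 °C → rt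
Reagents that add atoms: none
Why: One-flask half-reduction/Wittig olefination, in which i-Bu2AlH stops at the tetrahedral i-Bu2Al–O hemiacetal of each ester at –78 °C and the dialdehyde released on warming is trapped by the stabilised α-methyl ylide, builds both trisubstituted enoates two-directionally with the usual >95:5 E selectivity; no stereocentre is formed.

Step 3
Reactants: 5 dimethyl (2E,9E)-2,10-dimethyl-6-methylideneundeca-2,9-dienedioate
Product: 7 dimethyl (2E,9E)-6-hydroperoxy-2,6,10-trimethylundeca-2,9-dienedioate, via triethylsilyl peroxide 6 (not isolated)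
Conditions: Co(thd)2 (5 mol %; thd = 2,2,6,6-tetramethylheptane-3,5-dionate), O2 (1 atm), Et3SiH (2 equiv), ClCH2CH2Cl, rt; then HCl (cat.), MeOH, 0 °C
Reagents that add atoms: dioxygen O=O
Why: Isayama–Mukaiyama hydroperoxysilylation, in which the Co–H species formed from Co(thd)2 and Et3SiH transfers a hydrogen atom only to the electron-rich 1,1-disubstituted alkene (Markovnikov, creating the C6 methyl and a tertiary radical that is trapped by O2 and silylated) while the electron-poor enoates are left alone, followed by acidic methanolysis of the O–Si bond; C6 carries two identical arms, so 7 is achiral.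

Step 4
Reactants: 7 dimethyl (2E,9E)-6-hydroperoxy-2,6,10-trimethylundeca-2,9-dienedioate
Product: 8 methyl (2R)-2-[(3S,6R)-6-[(3E)-5-methoxy-4-methyl-5-oxopent-3-en-1-yl]-6-methyl-1,2-dioxan-3-yl]propanoate
Conditions: cinchona-derived amine–squaramide (squaramide of 9-amino-9-deoxy-epi-quinine or -epi-quinidine and 3,5-bis(trifluoromethyl)aniline, 10 mol %) of the handedness that delivers 8, PhCF3, –20 °C, 72 h
Reagents that add atoms: none
Why: Proposed new method: enantioselective desymmetrising 6-exo-trig peroxy-Michael cyclisation with stereocontrolled protonation — the quinuclidine nitrogen of the bifunctional catalyst deprotonates the tertiary OOH (pKa about 13) to a chiral ammonium peroxide ion pair while the squaramide N–H bonds clamp the carbonyl of one of the two enantiotopic (E)-2-methylenoate arms; attack then runs through a chair-like transition state in which the reacting enoate and the spare arm are both equatorial and the small C6 methyl takes the axial site next to the catalyst-bound peroxide oxygen (this choice of arm fixes C6 as R), the catalyst selects the enoate face that gives 3S, and the ester enolate is protonated by the ammonium ion anti to the new C–O bond (net anti addition across the E alkene, the sense favoured stereoelectronically in hetero-Michael additions to 2-methyl-2-enoates), giving 2R; the closest known reactions are the racemic amine-mediated (Et2NH/CF3CH2OH) cyclisation of unsaturated hydroperoxides to 1,2-dioxanes, the Brønsted-acid-catalysed desymmetrisation of peroxyquinols by oxa-Michael addition, and squaramide- or iminophosphorane-catalysed intramolecular oxa- and sulfa-Michael additions to unsaturated esters with enantioselective protonation.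

Step 5
Reactants: 8 methyl (2R)-2-[(3S,6R)-6-[(3E)-5-methoxy-4-methyl-5-oxopent-3-en-1-yl]-6-methyl-1,2-dioxan-3-yl]propanoate
Product: 9 methyl (2R)-2-[(3S,6S)-6-methyl-6-(3-oxopropyl)-1,2-dioxan-3-yl]propanoate
Conditions: O3, CH2Cl2, –78 °C; then Me2S, –78 °C → rt
Reagents that add atoms: ozone [O-][O+]=O
Why: Ozonolysis with reductive work-up cleaves the only C=C of 8 to the aldehyde, while the hindered dialkyl peroxide and the three stereocentres are untouched (the C6 descriptor changes from R to S only because the CIP priorities change).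

Step 6
Reactants: 10 4-(2,6,6-trimethylcyclohex-1-en-1-yl)butan-2-one (dihydro-β-ionone)
Product: 11 N'-[(2E)-4-(2,6,6-trimethylcyclohex-1-en-1-yl)butan-2-ylidene]-2,4,6-tri(propan-2-yl)benzenesulfonohydrazide
Conditions: 2,4,6-tri(propan-2-yl)benzenesulfonohydrazide (1.05 equiv), HCl (cat.), MeOH, rt
Reagents that add atoms: 2,4,6-tri(propan-2-yl)benzenesulfonohydrazide CC(C)c1cc(C(C)C)c(S(=O)(=O)NN)c(C(C)C)c1
Why: Hydrazone condensation of the methyl ketone gives the E-sulfonylhydrazone needed for a regioselective Shapiro reaction; no stereocentre is formed.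

Step 7
Reactants: 11 N'-[(2E)-4-(2,6,6-trimethylcyclohex-1-en-1-yl)butan-2-ylidene]-2,4,6-tri(propan-2-yl)benzenesulfonohydrazide, 9 methyl (2R)-2-[(3S,6S)-6-methyl-6-(3-oxopropyl)-1,2-dioxan-3-yl]propanoate
Product: 13 methyl (2R)-2-[(3S,6R)-6-[(3RS)-3-hydroxy-4-methylidene-6-(2,6,6-trimethylcyclohex-1-en-1-yl)hexyl]-6-methyl-1,2-dioxan-3-yl]propanoate, via alkenyllithium 12 (not isolated)
Conditions: 11 (1.2 equiv), n-BuLi (2.4 equiv), THF, –78 → 0 °C; recool to –78 °C, cannulate into 9 (1.0 equiv) in THF, –78 °C, 15 min; then H2O
Reagents that add atoms: none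
Why: Shapiro reaction followed by 1,2-addition, in which double deprotonation at the methyl group syn to the sulfonamide nitrogen and loss of sulfinate and N2 give the 1,1-disubstituted alkenyllithium, which adds to the aldehyde at –78 °C much faster than to the methyl ester or the hindered peroxide; the new carbinol centre forms without control (about 1:1) and is erased in step 8.

Step 8
Reactants: 13 methyl (2R)-2-[(3S,6R)-6-[(3RS)-3-hydroxy-4-methylidene-6-(2,6,6-trimethylcyclohex-1-en-1-yl)hexyl]-6-methyl-1,2-dioxan-3-yl]propanoate
Product: 14 methyl (2R)-2-[(3S,6S)-6-methyl-6-[4-methylidene-3-oxo-6-(2,6,6-trimethylcyclohex-1-en-1-yl)hexyl]-1,2-dioxan-3-yl]propanoate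
Conditions: Dess–Martin periodinane (1.3 equiv), CH2Cl2, 0 °C → rt
Reagents that add atoms: none
Why: Dess–Martin oxidation converts both allylic alcohol epimers into one α-methylene ketone under neutral conditions that leave the peroxide, the tetrasubstituted alkene and the C2 stereocentre alone.

Step 9
Reactants: 14 methyl (2R)-2-[(3S,6S)-6-methyl-6-[4-methylidene-3-oxo-6-(2,6,6-trimethylcyclohex-1-en-1-yl)hexyl]-1,2-dioxan-3-yl]propanoate
Product: 15 methyl (2R)-2-[(3S,6R)-6-[(3R)-3-hydroxy-4-methylidene-6-(2,6,6-trimethylcyclohex-1-en-1-yl)hexyl]-6-methyl-1,2-dioxan-3-yl]propanoate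
Conditions: (S)-2-methyl-CBS-oxazaborolidine (20 mol %), catecholborane (1.8 equiv), toluene, –78 °C; then MeOH, aqueous work-up
Reagents that add atoms: none
Why: Corey–Bakshi–Shibata reduction, in which the α-substituted vinyl group acts as the large and the CH2CH2 chain as the small ketone substituent, delivers hydride with the (S)-catalyst to the face that gives the (3R)-allylic alcohol under catalyst control (1,2-reduction only), while catecholborane at –78 °C leaves the ester and the dialkyl peroxide alone.

Step 10
Reactants: 15 methyl (2R)-2-[(3S,6R)-6-[(3R)-3-hydroxy-4-methylidene-6-(2,6,6-trimethylcyclohex-1-en-1-yl)hexyl]-6-methyl-1,2-dioxan-3-yl]propanoate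
Product: 16 (2R)-2-[(3S,6R)-6-[(3R)-3-hydroxy-4-methylidene-6-(2,6,6-trimethylcyclohex-1-en-1-yl)hexyl]-6-methyl-1,2-dioxan-3-yl]propanoic acid
Conditions: LiOH·H2O (3 equiv), THF/H2O 3:1, 0 °C → rt; then 1 M HCl to pH 3
Reagents that add atoms: lithium hydroxide [Li+].[OH-]
Why: Saponification cleaves the methyl ester under mild conditions of the kind used on 1,2-dioxane propanoate esters without opening the ring or epimerising C2, and acidification gives the free acid.

**Compound list**

1 | diethyl 4-oxoheptanedioate | CCOC(=O)CCC(=O)CCC(=O)OCC | starting material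
2 | diethyl 4-methylideneheptanedioate | CCOC(=O)CCC(=C)CCC(=O)OCC | intermediate
3 | methyl 2-(triphenyl-λ5-phosphanylidene)propanoate | COC(=O)C(C)=P(c1ccccc1)(c1ccccc1)c1ccccc1 | starting material
4 | 4-methylideneheptanedial | O=CCCC(=C)CCC=O | intermediate
5 | dimethyl (2E,9E)-2,10-dimethyl-6-methylideneundeca-2,9-dienedioate | COC(=O)/C(C)=C/CCC(=C)CC/C=C(\C)C(=O)OC | intermediate
6 | dimethyl (2E,9E)-2,6,10-trimethyl-6-[(triethylsilyl)peroxy]undeca-2,9-dienedioate | COC(=O)/C(C)=C/CCC(C)(OO[Si](CC)(CC)CC)CC/C=C(\C)C(=O)OC | intermediate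
7 | dimethyl (2E,9E)-6-hydroperoxy-2,6,10-trimethylundeca-2,9-dienedioate | COC(=O)/C(C)=C/CCC(C)(OO)CC/C=C(\C)C(=O)OC | intermediate
8 | methyl (2R)-2-[(3S,6R)-6-[(3E)-5-methoxy-4-methyl-5-oxopent-3-en-1-yl]-6-methyl-1,2-dioxan-3-yl]propanoate | COC(=O)/C(C)=C/CC[C@]1(C)CC[C@@H]([C@@H](C)C(=O)OC)OO1 | intermediate
9 | methyl (2R)-2-[(3S,6S)-6-methyl-6-(3-oxopropyl)-1,2-dioxan-3-yl]propanoate | O=CCC[C@]1(C)CC[C@@H]([C@@H](C)C(=O)OC)OO1 | intermediate
10 | 4-(2,6,6-trimethylcyclohex-1-en-1-yl)butan-2-one (dihydro-β-ionone) | CC(=O)CCC1=C(C)CCCC1(C)C | starting material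
11 | N'-[(2E)-4-(2,6,6-trimethylcyclohex-1-en-1-yl)butan-2-ylidene]-2,4,6-tri(propan-2-yl)benzenesulfonohydrazide | C/C(CCC1=C(C)CCCC1(C)C)=N\NS(=O)(=O)c1c(C(C)C)cc(C(C)C)cc1C(C)C | intermediate
12 | [4-(2,6,6-trimethylcyclohex-1-en-1-yl)but-1-en-2-yl]lithium | [Li]C(=C)CCC1=C(C)CCCC1(C)C | intermediate
13 | methyl (2R)-2-[(3S,6R)-6-[(3RS)-3-hydroxy-4-methylidene-6-(2,6,6-trimethylcyclohex-1-en-1-yl)hexyl]-6-methyl-1,2-dioxan-3-yl]propanoate (carbinol epimers) | C=C(CCC1=C(C)CCCC1(C)C)C(O)CC[C@]1(C)CC[C@@H]([C@@H](C)C(=O)OC)OO1 | intermediate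
14 | methyl (2R)-2-[(3S,6S)-6-methyl-6-[4-methylidene-3-oxo-6-(2,6,6-trimethylcyclohex-1-en-1-yl)hexyl]-1,2-dioxan-3-yl]propanoate | C=C(CCC1=C(C)CCCC1(C)C)C(=O)CC[C@]1(C)CC[C@@H]([C@@H](C)C(=O)OC)OO1 | intermediate
15 | methyl (2R)-2-[(3S,6R)-6-[(3R)-3-hydroxy-4-methylidene-6-(2,6,6-trimethylcyclohex-1-en-1-yl)hexyl]-6-methyl-1,2-dioxan-3-yl]propanoate | C=C(CCC1=C(C)CCCC1(C)C)[C@H](O)CC[C@]1(C)CC[C@@H]([C@@H](C)C(=O)OC)OO1 | intermediate
16 | (2R)-2-[(3S,6R)-6-[(3R)-3-hydroxy-4-methylidene-6-(2,6,6-trimethylcyclohex-1-en-1-yl)hexyl]-6-methyl-1,2-dioxan-3-yl]propanoic acid | C=C(CCC1=C(C)CCCC1(C)C)[C@H](O)CC[C@]1(C)CC[C@@H]([C@@H](C)C(=O)O)OO1 | target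

**Step count and risks**

Total steps: 10. Longest linear sequence: 9 (steps 1–5 and 7–10); step 6 is a one-step side branch.

Steps most likely to fail:

Step 4 (the new reaction). Risks are slow addition to the α-methyl enoate, weak discrimination between the two arms (intrinsic methyl-versus-chain selectivity at C6 is close to nil, so it rests on the catalyst), and unselective protonation at C2. Fallback with known chemistry: starting from 7, the established amine-mediated hydroperoxide Michael cyclisation (Et2NH, CF3CH2OH, rt) closes the dioxane without asymmetric induction. The (2R*,3S*,6R*) diastereomer is separated from its C6 and C2 epimers on silica as the racemate, that is 8 together with its mirror image methyl (2S)-2-[(3R,6S)-6-[(3E)-5-methoxy-4-methyl-5-oxopent-3-en-1-yl]-6-methyl-1,2-dioxan-3-yl]propanoate F1. Preparative HPLC on a chiral stationary phase removes F1, and the route is rejoined at 8.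

Step 7. The risk is that the strongly basic alkenyllithium attacks the methyl ester or the O–O bond of 9, or epimerises C2. Fallback: set out again from 11 and 9, but change the metal and form the C–C bond and the carbinol stereocentre in one catalytic event. Alkenyllithium 12 is generated as before and transmetallated with ZnBr2 (0.5 equiv) to bis[4-(2,6,6-trimethylcyclohex-1-en-1-yl)but-1-en-2-yl]zinc F2. The solvent is changed to toluene, LiBr and ArSO2Li are masked with N,N,N',N'-tetraethylethylenediamine, and F2 is added to 9 at 0 °C with (–)-3-exo-morpholinoisoborneol (5 mol %) as catalyst. This amino-alcohol-catalysed alkenylzinc addition delivers the alkenyl group to the Si face and gives the 3R carbinol, and organozinc reagents leave esters and dialkyl peroxides alone. The fallback returns directly at 15, bypassing 13, 14 and steps 8 and 9. It is shorter than the main sequence but less certain in selectivity because of the lithium salts, which is why it is not the first choice.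

Step 9. Risks are attack of the borane on the peroxide and low facial selectivity because both ketone substituents are long chains. Fallback: starting from 14, replace the chemical reductant by an enzyme. Commercial NADPH-dependent ketoreductases are screened for an (R)-selective enzyme (isopropanol as terminal reductant, pH 7 buffer with DMSO cosolvent, 30 °C), and the route is rejoined at 15. This fallback creates no compound outside the list (entry F0).

Further compounds
F1 | step 4 | methyl (2S)-2-[(3R,6S)-6-[(3E)-5-methoxy-4-methyl-5-oxopent-3-en-1-yl]-6-methyl-1,2-dioxan-3-yl]propanoate | COC(=O)/C(C)=C/CC[C@@]1(C)CC[C@H]([C@H](C)C(=O)OC)OO1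
F2 | step 7 | bis[4-(2,6,6-trimethylcyclohex-1-en-1-yl)but-1-en-2-yl]zinc | C=C(CCC1=C(C)CCCC1(C)C)[Zn]C(=C)CCC1=C(C)CCCC1(C)C
F0 | step 9 | none | none
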